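Each initiator gives two initiating radicals, so a charge of 10 mM can release 20.0 mM; call this count the radical budget B.

| setting | cedar | birch | Saturday's | Sunday's | Thursday's | Wednesday's |
|---|---|---|---|---|---|---|
| starting material | 0.040 M | 0.040 M | 0.040 M | 0.12 M | 0.30 M | 1.0 M |
| partner | 0.80 M | 0.40 M | 0.800 M | 0.800 M | 0.800 M | 0.800 M |
| transfer agent | 0.10 M | 0.10 M | 0.100 M | 0.100 M | 0.100 M | 0.100 M |
| initiator | 15 mM | 10 mM | 10 mM | 10 mM | 10 mM | 10 mM |
| remark | run made earlier | run made earlier |  |  |  |  |
| time |  |  | 4.0 min | 4.0 min | 4.0 min | 4.0 min |

| run | time / s | target / % |
|---|---|---|
| cedar | 10.0 | 12 |
| cedar | 30.0 | 25 |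
| cedar | 50.0 | 33 |
| cedar | 80.0 | 28 |
| birch | 10.0 | 7 |
| birch | 30.0 | 15 |
| birch | 50.0 | 23 |
| birch | 80.0 | 22 |

(standard deviation of a reading: 2 percentage points)

- percent here means starting material units held: one ended chains B counts as two
- the earlier runs were read with a standard deviation of 2 percentage points
- what may be going on: 2 second chain carrier -> ended chains A; target -> over-reaction product; transfer agent + first chain carrier -> side product + idle radical; 2 idle radical -> ended radicals; initiator -> 2 initiating radical; 2 first chain carrier -> ended chains B; starting material + initiating radical -> capped initiator + first chain carrier; partner + first chain carrier -> target + second chain carrier; starting material + second chain carrier -> by-product + first chain carrier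
- "hardly changes" means that all values lie within two and a half points (for a concentration: within two and a half percent of the largest)

1. amount of target at the end, in percent of the starting material charged for Saturday's, Sunday's, Thursday's, Wednesday's, in this order
2. the shape of the row from first to last (rises all the way / falls all the way / falls, then rises / rises, then falls / hardly changes)

Divide the target held in a run by that run's own budget and call the result h, target held per radical. Cedar's highest reading gives h = 0.440, and birch's gives 0.460. Birch carries the same initiator charge as the new flasks.

Ben holds that h is what matters. It barely moved although birch had 0.40 M of partner against cedar's 0.80 M, so he expects a peak near 9.20 mM of target at any charge c of starting material. As a percentage that is 23.0% in Saturday's flask and 0.920% in Wednesday's, a fall by a factor of 25.0.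

Ann objects. Cedar and birch share one charge, 0.040 M, so h has not been tried against c. The step in which starting material meets the second chain carrier returns a first chain carrier, and its rate grows with c. A radical should therefore turn more often in a richer flask, target should follow c, and the percentage should hardly change.

Her row has a price. Cedar's last reading, 28%, held at 1.0 M in Wednesday's flask means 14.0 target per radical of B, far more than the readings of h, by a factor of 30.4.

So my own reckoning goes with Ben on direction: the row falls. Ann's step stays in the list of what may go on, though, so I put the fall below Ben's factor, and I commit to no figures beyond that.

The forecast gives 6%, 4.5%, 2.5% and 1%, a row that falls all the way, and says “More starting material recycles the second carrier better, so absolute target rises, but less than proportionally”.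

The flask gives 7.54%, 6.07%, 4.43% and 1.76%: the row falls all the way, in the direction Ben gave.

    2 second chain carrier → ended chains A (k = 2.00 × 10⁸ M⁻¹ s⁻¹)
    target → over-reaction product (k = 0.0170 s⁻¹)
    transfer agent + first chain carrier → side product + idle radical (kL = 13000 M⁻¹ s⁻¹)
    2 idle radical → ended radicals (k = 1.00 × 10⁶ M⁻¹ s⁻¹)
    initiator → 2 initiating radical (k = 0.0110 s⁻¹)
    2 first chain carrier → ended chains B (k = 5.70 × 10⁸ M⁻¹ s⁻¹)
    starting material + initiating radical → capped initiator + first chain carrier (k = 4.70 × 10⁵ M⁻¹ s⁻¹)
    partner + first chain carrier → target + second chain carrier (k = 16000 M⁻¹ s⁻¹)
    starting material + second chain carrier → by-product + first chain carrier (k = 7700 M⁻¹ s⁻¹)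

Ann keeps the low end: from Saturday's to Sunday's the charge grows 3.00-fold and the row drops 1.5 percentage points. In Saturday's flask the half-life of target by its loss to over-reaction product alone, 0.68 min, is short against 4.0 min. Target plus over-reaction product, counted against the full B, gives a rough kinetic chain length: 1.47 per radical in Saturday's flask and 7.83 in Wednesday's, below the 14.0 of Ann's row.

The numbers in the tables come from a simulation with constants of no real substance.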